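**Retrosynthetic overview**
1. 2,3,4,7-Tetrabromoindole ⇒ rac-4,7-dibromo-3-hydroxyindolin-2-one. C2 (acid level) and C3 (alcohol level) already have the oxidation levels of a 2,3-dibromoindole, so two C–O → C–Br exchanges and aromatization finish the synthesis.
2. That dioxindole ⇒ 2-amino-3,6-dibromobenzaldehyde + tribromomethanide (from CHBr3), a carboxyl-anion (acyl-anion-type) equivalent. The C2–C3 bond joins two carbons that are both natively electrophilic carbonyl carbons; Jocic–Reeve unmasking and lactam closure follow in the same flask.
3. Amino aldehyde ⇒ 3,6-dibromo-2-fluorobenzaldehyde (F → NH2 by SNAr) ⇒ 1,4-dibromo-2-fluorobenzene (ortho-lithiation, DMF).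
4. Ring order: the benzene ring is bought with both aryl bromines in place; the five-membered ring is closed once, in the key step (C2–C3, then N1–C2), and aromatized last.

Assumption: the target is a flat, achiral indole with no stereocentre, so no enantiocontrol is needed; the stereocentres of compounds 3 and 6–10 are formed racemic and are gone before the end.

**Step 1**
Reactants: 1 1,4-dibromo-2-fluorobenzene
Product: 4 3,6-dibromo-2-fluorobenzaldehyde, via (3,6-dibromo-2-fluorophenyl)lithium 2 (not isolated), via lithium (3,6-dibromo-2-fluorophenyl)(dimethylamino)methanolate 3 (not isolated)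
Conditions: LiN(iPr)2 (1.1 equiv, commercial solution), THF, −78 °C, 1 h; DMF (1.5 equiv), −78 °C, 30 min; 1 M HCl, −78 °C to rt
Reagents that add atoms: N,N-dimethylformamide, CN(C)C=O
Why: Directed ortho-lithiation, in which the proton between fluorine and bromine is the most acidic and is removed at −78 °C without bromine–lithium exchange or benzyne formation, followed by Bouveault-type formylation of 2 with DMF through the tetrahedral adduct 3, which releases the aldehyde only on acidic quench.

**Step 2**
Reactants: 4 3,6-dibromo-2-fluorobenzaldehyde
Product: 5 2-amino-3,6-dibromobenzaldehyde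
Conditions: 28% aq. NH3 (10 equiv), DMSO, 80 °C, sealed tube, 12 h
Reagents that add atoms: ammonia, N
Why: Nucleophilic aromatic substitution by addition–elimination, in which the fluorine ortho to the formyl group is the activated site and fluoride is a far better leaving group than either bromide, giving an ortho-amino aldehyde that is a hydrogen-bonded vinylogous formamide flanked by bromines and therefore does not self-condense.

**Step 3** (key step)
Reactants: 5 2-amino-3,6-dibromobenzaldehyde
Product: 9 rac-4,7-dibromo-3-hydroxyindolin-2-one, via rac-1-(2-amino-3,6-dibromophenyl)-2,2,2-tribromoethan-1-ol 6 (not isolated), via rac-3,6-dibromo-2-(3,3-dibromooxiran-2-yl)aniline 7 (not isolated), via rac-2-(2-amino-3,6-dibromophenyl)-2-hydroxyacetic acid 8 (not isolated)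
Conditions: CHBr3 (1.3 equiv), KOH (6 equiv), LiCl (2 equiv), 1,4-dioxane/H2O (1:1), 0–5 °C, 24 h, Ar; then 6 M HCl to pH 1, 40 °C, 1 h
Reagents that add atoms: bromoform, BrC(Br)Br; potassium hydroxide, [K+].[OH-]
Why: Tribromomethanide from CHBr3 and KOH is a carboxyl-anion equivalent that adds to the aldehyde carbon of 5 to give 6, and the Jocic–Reeve reaction in its one-pot aldehyde/bromoform/KOH/LiCl form then closes the alkoxide to dibromooxirane 7, opens it with hydroxide at the benzylic carbon and collapses the CBr2 carbon to the carboxylate, so that acidification gives 8, which lactamizes onto the ortho amine to 9; the new C3 stereocentre is formed racemic because it becomes sp2 in step 4.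

**Step 4**
Reactants: 9 rac-4,7-dibromo-3-hydroxyindolin-2-one
Product: 11 2,3,4,7-tetrabromo-1H-indole, via rac-3,4,7-tribromoindolin-2-one 10 (not isolated)
Conditions: PBr3 (0.5 equiv), ClCH2CH2Cl, 0 °C to rt, 2 h; then POBr3 (2.5 equiv), 80 °C, 6 h; poured onto ice
Reagents that add atoms: phosphorus tribromide, BrP(Br)Br; phosphorus oxybromide, O=P(Br)(Br)Br
Why: Proposed new method: PBr3 first exchanges the C3 hydroxyl (benzylic and alpha to the lactam carbonyl) for bromide to give 10, then POBr3 activates the lactam oxygen so that bromide takes its place at C2, and loss of the acidic C3 proton gives the aromatic indole with both new bromines in place and no stereocentre left; the closest known reactions are the POBr3 conversion of oxindoles (including 3-substituted ones) into 2-bromoindoles and the PBr3 deoxybromination of mandelate-type alpha-hydroxy carbonyl compounds.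

**Compound list**
1 | 1,4-dibromo-2-fluorobenzene | Fc1cc(Br)ccc1Br | starting material
2 | (3,6-dibromo-2-fluorophenyl)lithium (not isolated) | [Li]c1c(F)c(Br)ccc1Br | intermediate
3 | lithium (3,6-dibromo-2-fluorophenyl)(dimethylamino)methanolate (racemic, not isolated) | [Li+].[O-]C(N(C)C)c1c(F)c(Br)ccc1Br | intermediate
4 | 3,6-dibromo-2-fluorobenzaldehyde | O=Cc1c(F)c(Br)ccc1Br | intermediate
5 | 2-amino-3,6-dibromobenzaldehyde | Nc1c(Br)ccc(Br)c1C=O | intermediate
6 | rac-1-(2-amino-3,6-dibromophenyl)-2,2,2-tribromoethan-1-ol (not isolated) | Nc1c(Br)ccc(Br)c1C(O)C(Br)(Br)Br | intermediate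
7 | rac-3,6-dibromo-2-(3,3-dibromooxiran-2-yl)aniline (not isolated) | Nc1c(Br)ccc(Br)c1C2OC2(Br)Br | intermediate
8 | rac-2-(2-amino-3,6-dibromophenyl)-2-hydroxyacetic acid (not isolated) | OC(=O)C(O)c1c(Br)ccc(Br)c1N | intermediate
9 | rac-4,7-dibromo-3-hydroxyindolin-2-one | O=C1Nc2c(Br)ccc(Br)c2C1O | intermediate
10 | rac-3,4,7-tribromoindolin-2-one (not isolated) | O=C1Nc2c(Br)ccc(Br)c2C1Br | intermediate
11 | 2,3,4,7-tetrabromo-1H-indole (achiral) | Brc1[nH]c2c(Br)ccc(Br)c2c1Br | target

**Totals**
Total step count: 4 (3 if the catalogue compound 4 is bought instead of made from the much cheaper 1).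
Longest linear sequence: 4 steps (1 → 4 → 5 → 9 → 11).

**Steps most likely to fail**

1. Step 3 (key step). The free aryl amine can be intercepted by dibromocarbene (isocyanide formation), it can open oxirane 7 at the CBr2 carbon (indoxyl-type by-products), and 9 autoxidizes in base if air gets in. The fallback sets out from 5 and comes back at 11, replacing the carboxyl-anion equivalent by a formyl-anion equivalent, nitromethane. Henry condensation of 5 with nitromethane (NH4OAc, MeNO2, 90 °C) gives (E)-3,6-dibromo-2-(2-nitrovinyl)aniline F1. Fe powder in AcOH/EtOH at 80 °C reduces the nitroalkene, and the ring amine closes onto the former nitro carbon with loss of ammonia to give 4,7-dibromo-1H-indole F2. N-Bromosuccinimide (2.1 equiv, DMF, 0 °C to rt) then brominates C3 and C2 to give 11, so this fallback also bypasses 9 and step 4.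

2. Step 4. If lactam activation outruns the C3 exchange, a 2-bromo indole oxygenated at C3 forms that cannot be carried on; 10 is also a reactive alkylating agent, and HBr at 80 °C may erode the product. The fallback sets out from 9 and comes back at 11, separating the two exchanges. PBr3 alone (CH2Cl2, 0 °C) gives 10, which is isolated. Zn dust in AcOH at rt removes its C3 bromine to give 4,7-dibromoindolin-2-one F3. POBr3 (ClCH2CH2Cl, 80 °C) converts this plain oxindole into 2,4,7-tribromo-1H-indole F4. N-Bromosuccinimide (1.05 equiv, DMF, 0 °C) brominates the free C3 position to give 11.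

3. Step 2. Ammonia condenses reversibly with the formyl group, which ties up material as aminal-type oligomers and weakens the activation for substitution. The fallback sets out from 4 and comes back at 5, using azide as the nitrogen nucleophile. NaN3 (DMSO, 50 °C) displaces fluoride to give 2-azido-3,6-dibromobenzaldehyde F5. Zn dust with NH4Cl (EtOH/H2O, rt) reduces the azide to the amine 5 without touching the aldehyde or the aryl bromides.

**Further compounds**
F1 | step 3 | (E)-3,6-dibromo-2-(2-nitrovinyl)aniline | Nc1c(Br)ccc(Br)c1/C=C/[N+](=O)[O-]
F2 | step 3 | 4,7-dibromo-1H-indole | Brc1ccc(Br)c2[nH]ccc12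
F3 | step 4 | 4,7-dibromoindolin-2-one | O=C1Cc2c(Br)ccc(Br)c2N1
F4 | step 4 | 2,4,7-tribromo-1H-indole | Brc1cc2c(Br)ccc(Br)c2[nH]1
F5 | step 2 | 2-azido-3,6-dibromobenzaldehyde | [N-]=[N+]=Nc1c(Br)ccc(Br)c1C=O
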